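**Strategy.** Ring A is built last by an Alder–Rickert reaction. The meta-dioxygenated triad C2(OH)–C3(Me)–C4(O-acyl) of ring A corresponds to 2-methylcyclohexane-1,3-dione, and C1 (CO2Me) together with C6 (Me) corresponds to methyl but-2-ynoate. One operation forms C1–C2 and C5–C6, closes ring A and aromatises it by loss of ethylene, with the depside ester already in place. The precursor is a cyclohexa-1,3-diene carrying a triisopropylsilyloxy group on one terminus, a methyl group on the other terminus, a second methyl group on the inner carbon next to the silyloxy carbon, and the bis-silylated ring B acid bound as an enol ester at the remaining inner carbon.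

Key step: step 8

Remark on the chemistry: the target has no stereocentre. Compounds 9 and 13 are racemic and lose their stereocentres in steps 7 and 8. Ring A is numbered C1 (CO2Me) to C6, ring B C1' (carbonyl-bearing carbon) to C6'. All three phenols are masked as fluoride-labile silyl ethers so that one final operation unmasks them. The bulkier triisopropylsilyl group sits on the diene because that vinylogous silyl ester must survive two amide-base steps.

Step 1
Reactants: 1 2,5-dimethylbenzene-1,3-diol (2,5-dimethylresorcinol)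
Product: 2 2,4-dihydroxy-3,6-dimethylbenzoic acid
Conditions: MeOMgOCO2Me (2 M in DMF), 120 °C; then cold 1 M HCl
Reagents that add atoms: methoxymagnesium methyl carbonate, COC(=O)O[Mg]OC
Why: Chelation-assisted Kolbe–Schmitt-type ortho-carboxylation of a resorcinol should occur at C4/C6, the only free and mutually equivalent positions, and the magnesium chelate of the salicylate should hold the carboxyl group against decarboxylation until the cold acidic quench.

Step 2
Reactants: 2 2,4-dihydroxy-3,6-dimethylbenzoic acid
Product: 3 5-chloro-2,4-dihydroxy-3,6-dimethylbenzoic acid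
Conditions: SO2Cl2 (1.05 equiv), Et2O, 0 °C to rt
Reagents that add atoms: sulfuryl chloride, O=S(=O)(Cl)Cl
Why: Electrophilic aromatic chlorination should take the single remaining ring hydrogen (C5'), which is ortho to one hydroxyl and para to the other, faster than ipso attack at the carboxyl-bearing carbon.

Step 3
Reactants: 3 5-chloro-2,4-dihydroxy-3,6-dimethylbenzoic acid
Product: 4 tert-butyldimethylsilyl 2,4-bis(tert-butyldimethylsilyloxy)-5-chloro-3,6-dimethylbenzoate
Conditions: TBSOTf (3.5 equiv), Et3N, CH2Cl2, 0 °C to rt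
Reagents that add atoms: tert-butyldimethylsilyl trifluoromethanesulfonate, CC(C)(C)[Si](C)(C)OS(=O)(=O)C(F)(F)F
Why: Exhaustive O-silylation with a silyl triflate should cap the two doubly flanked phenols, which a silyl chloride would take only slowly, and at the same time turn the acid into a silyl ester, the handle for step 4.

Step 4
Reactants: 4 tert-butyldimethylsilyl 2,4-bis(tert-butyldimethylsilyloxy)-5-chloro-3,6-dimethylbenzoate
Product: 5 2,4-bis(tert-butyldimethylsilyloxy)-5-chloro-3,6-dimethylbenzoyl chloride
Conditions: (COCl)2 (1.2 equiv), DMF (cat.), CH2Cl2, 0 °C to rt; evaporate under high vacuum, use crude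
Reagents that add atoms: oxalyl chloride, ClC(=O)C(=O)Cl
Why: The chloroiminium salt from DMF and oxalyl chloride should exchange the silyl ester for an acyl chloride without releasing HCl (silyl ester to acid chloride conversion), so the two aryl silyl ethers stay in place; the volatile silyl chloride is pumped off so that it cannot compete for the enolate in step 7.

Step 5
Reactants: 6 2-methylcyclohexane-1,3-dione
Product: 7 2-methyl-3-(triisopropylsilyloxy)cyclohex-2-en-1-one
Conditions: TIPSOTf (1.1 equiv), Et3N, CH2Cl2, 0 °C
Reagents that add atoms: triisopropylsilyl trifluoromethanesulfonate, CC(C)[Si](OS(=O)(=O)C(F)(F)F)(C(C)C)C(C)C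
Why: O-silylation of the enolised 1,3-dione should give the vinylogous silyl ester, in which one carbonyl is masked and the bulky silyl group resists transfer in the base steps that follow.

Step 6
Reactants: 7 2-methyl-3-(triisopropylsilyloxy)cyclohex-2-en-1-one
Product: 9 racemic 2,6-dimethyl-3-(triisopropylsilyloxy)cyclohex-2-en-1-one, via lithium enolate 8 (not isolated)
Conditions: LiN(iPr)2 (1.1 equiv), THF, −78 °C; MeI, −78 to 0 °C
Reagents that add atoms: iodomethane, CI
Why: Kinetic α'-deprotonation of a vinylogous ester and C-alkylation of the cross-conjugated enolate (Stork–Danheiser-type alkylation) should place the methyl group at C6 of the enone (later C5 of ring A); the new stereocentre forms as a racemate and is erased in step 7.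

Step 7
Reactants: 9 racemic 2,6-dimethyl-3-(triisopropylsilyloxy)cyclohex-2-en-1-one; 5 2,4-bis(tert-butyldimethylsilyloxy)-5-chloro-3,6-dimethylbenzoyl chloride
Product: 11 1,3-dimethyl-4-(triisopropylsilyloxy)cyclohexa-1,3-dien-2-yl 2,4-bis(tert-butyldimethylsilyloxy)-5-chloro-3,6-dimethylbenzoate, via lithium dienolate 10 (not isolated)
Conditions: LiN(iPr)2 (1.05 equiv), THF, −78 °C; then 5, DMPU, −78 to 0 °C
Reagents that add atoms: none
Why: The second kinetic α'-deprotonation gives a fully substituted enolate whose carbon terminus is too hindered for C-acylation by a doubly ortho-substituted aroyl chloride, so O-acylation (enol ester formation) should prevail, helped by the dipolar cosolvent.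

Step 8
Reactants: 11 1,3-dimethyl-4-(triisopropylsilyloxy)cyclohexa-1,3-dien-2-yl 2,4-bis(tert-butyldimethylsilyloxy)-5-chloro-3,6-dimethylbenzoate; 12 methyl but-2-ynoate
Product: 14 methyl 4-[2,4-bis(tert-butyldimethylsilyloxy)-5-chloro-3,6-dimethylbenzoyloxy]-3,5,6-trimethyl-2-(triisopropylsilyloxy)benzoate, via bicyclooctadiene adduct 13 (not isolated)
Conditions: 12 (5 equiv), BHT (cat.), mesitylene, sealed tube, 150 °C
Reagents that add atoms: none
Why: A thermal [4+2] cycloaddition of the ring-locked s-cis diene of 11 with the ynoate should give bicyclo[2.2.2]octadiene 13, whose CH2–CH2 bridge is then expelled as ethylene in a retro-[4+2] driven by aromatisation (Alder–Rickert reaction). The closest known case is the reaction of 1-alkoxy- or 1-silyloxy-3-silyloxycyclohexa-1,3-dienes with alkynoates, which gives 2,4-dioxygenated benzoates in the same way. Ring A is closed as a six-membered carbocycle by intermolecular [4+2] union of a four-carbon and a two-carbon unit, forming C1–C2 and C5–C6 in one operation. The step needs regioselectivity only: the ester-bearing alkyne carbon must end up next to the silyloxy carbon. Both oxygens, the terminal silyloxy group through the diene and the inner aroyloxy group as an enol ester, raise the HOMO coefficient at the methyl-bearing terminus, which should therefore bond to the electrophilic β-carbon of the ynoate and leave the silyloxy terminus to bond to the α-carbon. No stereocentre remains, because the two bridgehead centres of 13 become aromatic carbons.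

Step 9
Reactants: 14 methyl 4-[2,4-bis(tert-butyldimethylsilyloxy)-5-chloro-3,6-dimethylbenzoyloxy]-3,5,6-trimethyl-2-(triisopropylsilyloxy)benzoate
Product: 15 methyl 4-(5-chloro-2,4-dihydroxy-3,6-dimethylbenzoyloxy)-2-hydroxy-3,5,6-trimethylbenzoate (target)
Conditions: Bu4NF (3.5 equiv), AcOH (4 equiv), THF, 0 °C to rt
Reagents that add atoms: none
Why: Fluoride-mediated cleavage of the three aryl silyl ethers under acetic acid buffering should free the phenols without phenoxide build-up, so the aryl ester link and the methyl ester are not touched.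

**Compound list**

1 | 2,5-dimethylbenzene-1,3-diol (2,5-dimethylresorcinol) | Cc1cc(O)c(C)c(O)c1 | starting material
2 | 2,4-dihydroxy-3,6-dimethylbenzoic acid | Cc1cc(O)c(C)c(O)c1C(=O)O | intermediate
3 | 5-chloro-2,4-dihydroxy-3,6-dimethylbenzoic acid | Cc1c(Cl)c(O)c(C)c(O)c1C(=O)O | intermediate
4 | tert-butyldimethylsilyl 2,4-bis(tert-butyldimethylsilyloxy)-5-chloro-3,6-dimethylbenzoate | Cc1c(Cl)c(O[Si](C)(C)C(C)(C)C)c(C)c(O[Si](C)(C)C(C)(C)C)c1C(=O)O[Si](C)(C)C(C)(C)C | intermediate
5 | 2,4-bis(tert-butyldimethylsilyloxy)-5-chloro-3,6-dimethylbenzoyl chloride | Cc1c(Cl)c(O[Si](C)(C)C(C)(C)C)c(C)c(O[Si](C)(C)C(C)(C)C)c1C(=O)Cl | intermediate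
6 | 2-methylcyclohexane-1,3-dione | CC1C(=O)CCCC1=O | starting material
7 | 2-methyl-3-(triisopropylsilyloxy)cyclohex-2-en-1-one | CC1=C(O[Si](C(C)C)(C(C)C)C(C)C)CCCC1=O | intermediate
8 | lithium 6-methyl-5-(triisopropylsilyloxy)cyclohexa-1,5-dien-1-olate | [Li]OC1=CCCC(O[Si](C(C)C)(C(C)C)C(C)C)=C1C | intermediate
9 | racemic 2,6-dimethyl-3-(triisopropylsilyloxy)cyclohex-2-en-1-one | CC1CCC(O[Si](C(C)C)(C(C)C)C(C)C)=C(C)C1=O | intermediate
10 | lithium 2,6-dimethyl-5-(triisopropylsilyloxy)cyclohexa-1,5-dien-1-olate | [Li]OC1=C(C)CCC(O[Si](C(C)C)(C(C)C)C(C)C)=C1C | intermediate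
11 | 1,3-dimethyl-4-(triisopropylsilyloxy)cyclohexa-1,3-dien-2-yl 2,4-bis(tert-butyldimethylsilyloxy)-5-chloro-3,6-dimethylbenzoate | CC(C)[Si](OC1=C(C)C(OC(=O)c2c(C)c(Cl)c(O[Si](C)(C)C(C)(C)C)c(C)c2O[Si](C)(C)C(C)(C)C)=C(C)CC1)(C(C)C)C(C)C | intermediate
12 | methyl but-2-ynoate | CC#CC(=O)OC | starting material
13 | racemic methyl 5-[2,4-bis(tert-butyldimethylsilyloxy)-5-chloro-3,6-dimethylbenzoyloxy]-3,4,6-trimethyl-1-(triisopropylsilyloxy)bicyclo[2.2.2]octa-2,5-diene-2-carboxylate (the two bridgehead centres are tied to each other by the bicycle) | COC(=O)C1=C(C)C2(C)CCC1(O[Si](C(C)C)(C(C)C)C(C)C)C(C)=C2OC(=O)c3c(C)c(Cl)c(O[Si](C)(C)C(C)(C)C)c(C)c3O[Si](C)(C)C(C)(C)C | intermediate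
14 | methyl 4-[2,4-bis(tert-butyldimethylsilyloxy)-5-chloro-3,6-dimethylbenzoyloxy]-3,5,6-trimethyl-2-(triisopropylsilyloxy)benzoate | COC(=O)c1c(C)c(C)c(OC(=O)c2c(C)c(Cl)c(O[Si](C)(C)C(C)(C)C)c(C)c2O[Si](C)(C)C(C)(C)C)c(C)c1O[Si](C(C)C)(C(C)C)C(C)C | intermediate
15 | methyl 4-(5-chloro-2,4-dihydroxy-3,6-dimethylbenzoyloxy)-2-hydroxy-3,5,6-trimethylbenzoate | COC(=O)c1c(C)c(C)c(OC(=O)c2c(C)c(Cl)c(O)c(C)c2O)c(C)c1O | target

**Step count.** Total: 9 steps. Longest linear sequence: 7 steps (steps 1, 2, 3, 4, 7, 8, 9); the ring A branch (steps 5 and 6) joins at step 7.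

**Steps most likely to fail**

1. Step 8. The cycloaddition may be too slow for a fully substituted diene and a weakly activated internal alkyne, so that thermal breakdown of the enol ester (acyl or silyl migration, hydrogen shift in the diene) outruns it. The fallback sets out from 5 and comes back at 15; it gives up the cycloaddition and takes ring A from a benzenoid. Commercial methyl 2,4-dihydroxy-3,6-dimethylbenzoate F1 is formylated at its only free ring position (Cl2CHOMe, TiCl4, CH2Cl2, 0 °C; Rieche formylation) to methyl 5-formyl-2,4-dihydroxy-3,6-dimethylbenzoate F2. Hydrogenolysis (H2, Pd/C, AcOH) should reduce the formyl group to methyl and give methyl 2,4-dihydroxy-3,5,6-trimethylbenzoate F3. Its C4 hydroxyl is the more acidic one and is not hydrogen-bonded to the ester; as the sodium phenoxide (NaH, 1 equiv, THF) it should be acylated selectively by 5 to methyl 4-[2,4-bis(tert-butyldimethylsilyloxy)-5-chloro-3,6-dimethylbenzoyloxy]-2-hydroxy-3,5,6-trimethylbenzoate F4. Buffered fluoride as in step 9 then gives 15.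

2. Step 7. Acyl transfer to the hindered enolate may be slow, so that proton exchange, enolate equilibration to the extended dienolate, or attack of the liberated amine on the acyl chloride takes over. The fallback sets out from 9 and comes back at 14; it postpones the ester bond until ring A is aromatic. Enolate 10 is trapped with Me3SiCl to give triisopropyl{[2,4-dimethyl-3-(trimethylsilyloxy)cyclohexa-1,3-dien-1-yl]oxy}silane F5, a bis(silyloxy)diene of the class for which the Alder–Rickert reaction is established. Heating with 12 should give, through racemic methyl 3,4,6-trimethyl-1-(triisopropylsilyloxy)-5-(trimethylsilyloxy)bicyclo[2.2.2]octa-2,5-diene-2-carboxylate F6 and loss of ethylene, methyl 3,5,6-trimethyl-2-(triisopropylsilyloxy)-4-(trimethylsilyloxy)benzoate F7. Brief treatment with citric acid in MeOH should remove only the labile trimethylsilyl ether and give methyl 4-hydroxy-3,5,6-trimethyl-2-(triisopropylsilyloxy)benzoate F8. Its sodium phenoxide (NaH, THF) is acylated with 5 to give 14.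

3. Step 2. Ipso attack of the chlorinating agent at the carboxyl-bearing carbon, with loss of CO2, or over-chlorination of the very electron-rich ring to cyclohexadienones may compete. The fallback sets out from 1 and comes back at 3; it introduces chlorine before the carboxyl group exists. Compound 1 with SO2Cl2 (1.0 equiv, Et2O, −20 °C) should give 4-chloro-2,5-dimethylbenzene-1,3-diol F9; the two free positions are equivalent, so only the degree of chlorination needs control. Carboxylation of F9 with MeOMgOCO2Me as in step 1 can occur only at the one remaining ring position and should deliver 3.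

**Further compounds**

F1 | step 8 | methyl 2,4-dihydroxy-3,6-dimethylbenzoate | COC(=O)c1c(C)cc(O)c(C)c1O
F2 | step 8 | methyl 5-formyl-2,4-dihydroxy-3,6-dimethylbenzoate | COC(=O)c1c(C)c(C=O)c(O)c(C)c1O
F3 | step 8 | methyl 2,4-dihydroxy-3,5,6-trimethylbenzoate | COC(=O)c1c(C)c(C)c(O)c(C)c1O
F4 | step 8 | methyl 4-[2,4-bis(tert-butyldimethylsilyloxy)-5-chloro-3,6-dimethylbenzoyloxy]-2-hydroxy-3,5,6-trimethylbenzoate | COC(=O)c1c(C)c(C)c(OC(=O)c2c(C)c(Cl)c(O[Si](C)(C)C(C)(C)C)c(C)c2O[Si](C)(C)C(C)(C)C)c(C)c1O
F5 | step 7 | triisopropyl{[2,4-dimethyl-3-(trimethylsilyloxy)cyclohexa-1,3-dien-1-yl]oxy}silane | CC1=C(O[Si](C)(C)C)C(C)=C(O[Si](C(C)C)(C(C)C)C(C)C)CC1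
F6 | step 7 | racemic methyl 3,4,6-trimethyl-1-(triisopropylsilyloxy)-5-(trimethylsilyloxy)bicyclo[2.2.2]octa-2,5-diene-2-carboxylate | COC(=O)C1=C(C)C2(C)CCC1(O[Si](C(C)C)(C(C)C)C(C)C)C(C)=C2O[Si](C)(C)C
F7 | step 7 | methyl 3,5,6-trimethyl-2-(triisopropylsilyloxy)-4-(trimethylsilyloxy)benzoate | COC(=O)c1c(C)c(C)c(O[Si](C)(C)C)c(C)c1O[Si](C(C)C)(C(C)C)C(C)C
F8 | step 7 | methyl 4-hydroxy-3,5,6-trimethyl-2-(triisopropylsilyloxy)benzoate | COC(=O)c1c(C)c(C)c(O)c(C)c1O[Si](C(C)C)(C(C)C)C(C)C
F9 | step 2 | 4-chloro-2,5-dimethylbenzene-1,3-diol | Cc1cc(O)c(C)c(O)c1Cl
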